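Wu leaves the flask more slowly than Zo does, and how much more slowly is the number you should carry.

all flasks: Zo 0.40 M

| run | Qa | Ky | remark | time |
|---|---|---|---|---|
| delta | 0.44 M | 0.12 M | the very flask that is asked about, followed so far |  |
| zeta | 0.44 M | 0.060 M | run made earlier |  |
| flask | 0.440 M | 0.120 M |  | 12 min |

| run | time / min | Wu / % | WuDx / % | Zo / % |
|---|---|---|---|---|
| delta | 0.167 | 36.7 | 0 | 61.8 |
| delta | 0.333 | 54.7 | 1.6 | 39.1 |
| delta | 0.500 | 63.4 | 5.9 | 24.1 |
| delta | 0.833 | 64.1 | 16.0 | 9.2 |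
| delta | 1.50 | 47.5 | 33.8 | 1.9 |
| delta | 2.50 | 26.3 | 51.2 | 0 |
| delta | 5.00 | 6.2 | 69.7 | 0 |
| zeta | 0.167 | 37.0 | 0.5 | 62.4 |
| zeta | 0.333 | 56.4 | 2.4 | 39.3 |
| zeta | 0.667 | 70.2 | 10.6 | 14.9 |
| zeta | 1.33 | 58.9 | 30.9 | 1.9 |
| zeta | 3.00 | 25.8 | 62.4 | 0.5 |
| zeta | 6.00 | 7.4 | 80.1 | 0.4 |
| zeta | 12.0 | 1.3 | 85.2 | 0 |

(scatter of a reading: 0.5 percentage points)

- the analysis behind the earlier runs scatters by 0.5 percentage points, standard deviation

1. time up to 12 min at which Wu stands highest
2. the amount of Wu, in percent of the Zo charged, at that time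

1. First instants. In delta, the flask in question, Zo reads 24.1% at 0.500 min, so it falls with a constant of 2.85 min⁻¹, a power of ten every 0.809 min. Zeta, with half the Ky, reads 39.3% at 0.333 min against 39.1% in delta at 0.333 min.

2. Middle. Delta's Wu reads 63.4% at 0.500 min and 64.1% at 0.833 min, while WuDx has reached 16.0%. By then Zo reads 9.2%, and at 1.50 min Wu is down to 47.5%, so delta's Wu tops out somewhere between 0.500 min and 1.50 min.

3. End. Take the tails as pseudo-first-order. Delta's Wu falls with 0.582 min⁻¹, and zeta's with 0.444 min⁻¹, which is slower. That is 0.0382 M⁻¹ s⁻¹ of loss constant per unit of [Ky].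

4. Peak. Call Wu's loss constant over Zo's the drain ratio, r, here 0.204. For two first-order steps in a row, the common logarithm of the peak fraction is r over one minus r, times the common logarithm of r: 0.256 times −0.690. My reckoning for delta is a peak of 66.5% at 0.701 min.

The forecast, from “a consecutive first-order fit”, says 65.5% at 0.68 min, a little lower and earlier than mine.

The flask gives 66.1% at 0.661 min.

    Zo → Wu (k = 0.0471 s⁻¹)
    Qa → Dx (k = 0.0140 s⁻¹)
    Wu + Dx → WuDx (k = 0.0484 M⁻¹ s⁻¹)
    Wu + Ky → WuKy (k = 0.0448 M⁻¹ s⁻¹)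

At 0.661 min this flask holds Zo 15.4% and Wu 66.1%. Feed equals loss at a peak, so their ratio, 0.233, is the drain ratio of that moment, beside 0.204 from the tail. In the neighbouring flask with 0.48 M of Ky, the slope from step 3 lifts Wu's loss constant to 1.41 min⁻¹, so the drain ratio becomes 0.494. The same logarithms give a peak of 50.2%, and that flask gives 49.7%. At 12.0 min it holds WuKy 64.3% against WuDx 35.7%.

The data are simulated on assumed constants.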